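The route exploits the hidden C2 symmetry of the 1,2-dioxolane: C3 and C5 each carry a methyl and a CH2 arm, and the methyls are trans. The defining disconnection removes both C–O bonds (O2–C3 and O1–C5) at once: one molecule of H2O2 is stitched between the two tertiary epoxide carbons of a C2-symmetric bis(2,3-epoxy alcohol). That single operation closes the ring and sets both quaternary peroxy stereocentres by double inversion of centres installed by a two-directional Sharpless epoxidation. The precursor is an acyclic, peroxide-free diepoxy diol made from a skipped dienediol; its two homotopic arms are later cut to vinyl groups and differentiated into the acetic acid and the triene chain.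

Key step: step 5

Remark: bromo ester 3 is taken as the geometrically pure (E)-isomer; reagents that only deliver atoms are named with SMILES on the reagent line and are not numbered.

Step 1
Reactants: 1 ethyl but-2-ynoate
Product: 2 ethyl (2E)-3-(tributylstannyl)but-2-enoate
Conditions: Bu3SnH, LDA, THF, 0 °C; CuBr·SMe2, −78 °C; then 1, MeOH, −78 °C
Reagents that add atoms: tributyltin hydride, CCCC[SnH](CCCC)CCCC
Why: Syn-stannylcupration of the ynoate puts tin on C3, and kinetic protonation of the α-copper species at −78 °C should give the (E)-β-stannyl enoate (Sn trans to CO2Et, methyl cis).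

Step 2
Reactants: 2 ethyl (2E)-3-(tributylstannyl)but-2-enoate; 3 ethyl (2E)-4-bromo-3-methylbut-2-enoate
Product: 4 diethyl (2E,5E)-3,5-dimethylhepta-2,5-dienedioate
Conditions: Pd2(dba)3 (2.5 mol %), AsPh3 (10 mol %), NMP, 45 °C
Reagents that add atoms: none
Why: Stille allyl–vinyl coupling joins the vinyl carbon (with retention) to the CH2 terminus of the allyl unit under neutral conditions, so both trisubstituted alkenes should stay E and the skipped diene should not move into conjugation.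

Step 3
Reactants: 4 diethyl (2E,5E)-3,5-dimethylhepta-2,5-dienedioate
Product: 5 (2E,5E)-3,5-dimethylhepta-2,5-diene-1,7-diol
Conditions: DIBAL-H (4.5 equiv), CH2Cl2, −78 to 0 °C; Rochelle salt work-up
Reagents that add atoms: none
Why: DIBAL-H reduces both enoates 1,2 to the allylic alcohols without touching the alkenes.

Step 4
Reactants: 5 (2E,5E)-3,5-dimethylhepta-2,5-diene-1,7-diol
Product: 6 (2S,3S,5S,6S)-2,3:5,6-diepoxy-3,5-dimethylheptane-1,7-diol
Conditions: Ti(OiPr)4 (20 mol %), L-(+)-diethyl tartrate (24 mol %), t-BuOOH (4 equiv, anhydrous), 4 Å MS, CH2Cl2, −20 °C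
Reagents that add atoms: tert-butyl hydroperoxide, CC(C)(C)OO
Why: Two-directional Sharpless asymmetric epoxidation of two geraniol-type (E)-allylic alcohols, in which L-(+)-tartrate delivers oxygen to the same face at each end (as geraniol gives the 2S,3S epoxide), should set all four centres under reagent control and leave the minor meso isomer as a separable diastereomer.

Step 5
Reactants: 6 (2S,3S,5S,6S)-2,3:5,6-diepoxy-3,5-dimethylheptane-1,7-diol
Product: 8 (1S,1'S)-1,1'-[(3R,5R)-3,5-dimethyl-1,2-dioxolane-3,5-diyl]di(ethane-1,2-diol), via hydroperoxy epoxide 7 (not isolated)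
Conditions: H2O2 (anhydrous, ca. 3 M in Et2O, 5 equiv), H3PMo12O40 (2 mol %), Et2O–THF, 0 °C to rt
Reagents that add atoms: hydrogen peroxide, OO
Why: The acid activates one epoxide and H2O2 opens it at the tertiary carbon C3 with inversion (borderline SN2) to give β-hydroxy hydroperoxide 7, whose terminal peroxide oxygen then opens the second activated epoxide at C5, again with inversion. The closest known reactions are the acid- or molybdenum-catalysed perhydrolysis of trisubstituted epoxides to β-hydroxy hydroperoxides and the intramolecular opening of epoxides by hydroperoxides. The ring closure is 5-exo-tet: the new ring holds O–O, C3, C4 and C5, and the epoxide C–O bond that breaks lies outside it. Both new stereocentres, C3 and C5 of the dioxolane, are fixed stereospecifically by backside attack on epoxide carbons already set in step 4, so the C2-symmetric (S,S,S,S)-diepoxide can only give the trans-dimethyl (3R,5R) ring. The step needs tertiary over secondary opening (cation stability at C3/C5, inductive deactivation of C2/C6 by CH2OH), peroxide over hydroxyl closure (α-effect and unhindered terminal oxygen of OOH against a secondary OH next to a quaternary carbon) and intra- over intermolecular second opening (high effective molarity of the 5-exo mode).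

Step 6
Reactants: 8 (1S,1'S)-1,1'-[(3R,5R)-3,5-dimethyl-1,2-dioxolane-3,5-diyl]di(ethane-1,2-diol)
Product: 9 (3R,5R)-3,5-dimethyl-1,2-dioxolane-3,5-dicarbaldehyde
Conditions: NaIO4 (2.5 equiv), THF–H2O (pH 7 buffer), 0 °C
Reagents that add atoms: none
Why: Malaprade glycol cleavage removes both CH2OH termini as formaldehyde under neutral conditions that a tetrasubstituted dialkyl peroxide tolerates, and the non-enolisable α-peroxy aldehydes cannot epimerise.

Step 7
Reactants: 9 (3R,5R)-3,5-dimethyl-1,2-dioxolane-3,5-dicarbaldehyde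
Product: 10 (3R,5R)-3,5-diethenyl-3,5-dimethyl-1,2-dioxolane
Conditions: Ph3PCH3Br (2.6 equiv), KOtBu (2.5 equiv), THF, 0 °C; then 9, −78 to 0 °C
Reagents that add atoms: methyltriphenylphosphonium bromide, C[P+](c1ccccc1)(c1ccccc1)c1ccccc1.[Br-]
Why: Wittig methylenation of the two non-enolisable aldehydes, a reaction type that dialkyl peroxides tolerate.

Step 8
Reactants: 10 (3R,5R)-3,5-diethenyl-3,5-dimethyl-1,2-dioxolane
Product: 12 2,2'-[(3S,5S)-3,5-dimethyl-1,2-dioxolane-3,5-diyl]di(ethan-1-ol), via bis(alkylborane) 11 (not isolated)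
Conditions: 9-BBN (2.4 equiv), THF, 0 °C to rt; then NaOAc (3 M aq.), 30% H2O2, 0 °C to rt
Reagents that add atoms: hydrogen peroxide, OO
Why: Brown hydroboration with 9-BBN places boron on the terminal carbon, away from the quaternary peroxy carbon, and buffered peroxide oxidation turns C–B into C–OH without opening the hindered O–O bond.

Step 9
Reactants: 12 2,2'-[(3S,5S)-3,5-dimethyl-1,2-dioxolane-3,5-diyl]di(ethan-1-ol)
Product: 13 2-[(3S,5R)-5-(2-bromoethyl)-3,5-dimethyl-1,2-dioxolan-3-yl]ethan-1-ol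
Conditions: CBr4 (1.0 equiv), PPh3 (1.0 equiv), CH2Cl2, 0 °C; unreacted 12 recycled
Reagents that add atoms: carbon tetrabromide, BrC(Br)(Br)Br
Why: Appel bromination of one of two homotopic primary alcohols is statistical but cannot create stereoisomers, and diol, monobromide and dibromide should separate easily.

Step 10
Reactants: 14 (3Z)-hex-3-en-1-ol
Product: 15 5-{[(3Z)-hex-3-en-1-yl]sulfanyl}-1-phenyl-1H-tetrazole
Conditions: 1-phenyl-1H-tetrazole-5-thiol, PPh3, DIAD, THF, 0 °C to rt
Reagents that add atoms: 1-phenyl-1H-tetrazole-5-thiol, Sc1nnnn1-c1ccccc1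
Why: Mitsunobu thioetherification of a primary alcohol leaves the Z alkene untouched.

Step 11
Reactants: 15 5-{[(3Z)-hex-3-en-1-yl]sulfanyl}-1-phenyl-1H-tetrazole
Product: 16 5-{[(3Z)-hex-3-en-1-yl]sulfonyl}-1-phenyl-1H-tetrazole
Conditions: (NH4)6Mo7O24·4H2O (10 mol %), 30% H2O2 (5 equiv), EtOH, 0 °C to rt
Reagents that add atoms: hydrogen peroxide, OO
Why: Molybdate-catalysed peroxide oxidation of sulfide to sulfone is much faster than epoxidation of an isolated disubstituted alkene.

Step 12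
Reactants: 17 pent-4-enal
Product: 18 (2E)-hepta-2,6-dienal
Conditions: Ph3P=CHCHO (1.05 equiv), toluene, 80 °C
Reagents that add atoms: (triphenylphosphoranylidene)acetaldehyde, O=CC=P(c1ccccc1)(c1ccccc1)c1ccccc1
Why: Wittig olefination with the stabilised formyl ylide should give the (E)-enal.

Step 13
Reactants: 16 5-{[(3Z)-hex-3-en-1-yl]sulfonyl}-1-phenyl-1H-tetrazole; 18 (2E)-hepta-2,6-dienal
Product: 19 (5E,7E,10Z)-trideca-1,5,7,10-tetraene
Conditions: KHMDS (1.1 equiv) added to 16 and 18, DME, −60 °C to rt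
Reagents that add atoms: none
Why: Julia–Kocienski olefination of a phenyltetrazolyl sulfone with an enal should form the new C7=C8 bond E-selectively, while the Z alkene from 14 and the E alkene from 18 are not touched.

Step 14
Reactants: 19 (5E,7E,10Z)-trideca-1,5,7,10-tetraene; 13 2-[(3S,5R)-5-(2-bromoethyl)-3,5-dimethyl-1,2-dioxolan-3-yl]ethan-1-ol
Product: 21 2-[(3S,5S)-3,5-dimethyl-5-[(7E,9E,12Z)-pentadeca-7,9,12-trien-1-yl]-1,2-dioxolan-3-yl]ethan-1-ol, via trienylborane 20 (not isolated)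
Conditions: 19, 9-BBN (1.0 equiv), THF, 0 °C to rt; then 13 (0.8 equiv), Pd(OAc)2 (4 mol %), PCy3 (8 mol %), K3PO4·H2O (1.2 equiv), THF, rt
Reagents that add atoms: none
Why: 9-BBN hydroborates only the monosubstituted alkene of 19, and the B-alkyl Suzuki–Miyaura alkyl–alkyl coupling with the primary bromide (Pd/PCy3) forms the C2'–C3' bond with the triene as a spectator on the boron partner.

Step 15
Reactants: 21 2-[(3S,5S)-3,5-dimethyl-5-[(7E,9E,12Z)-pentadeca-7,9,12-trien-1-yl]-1,2-dioxolan-3-yl]ethan-1-ol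
Product: 22 2-[(3R,5S)-3,5-dimethyl-5-[(7E,9E,12Z)-pentadeca-7,9,12-trien-1-yl]-1,2-dioxolan-3-yl]acetaldehyde
Conditions: Dess–Martin periodinane, NaHCO3, CH2Cl2, 0 °C
Reagents that add atoms: none
Why: Dess–Martin oxidation is non-basic, so the β-peroxy aldehyde should not undergo retro-oxa-Michael ring opening and the triene is not affected.

Step 16
Reactants: 22 2-[(3R,5S)-3,5-dimethyl-5-[(7E,9E,12Z)-pentadeca-7,9,12-trien-1-yl]-1,2-dioxolan-3-yl]acetaldehyde
Product: 23 2-[(3R,5S)-3,5-dimethyl-5-[(7E,9E,12Z)-pentadeca-7,9,12-trien-1-yl]-1,2-dioxolan-3-yl]acetic acid (CNP0215994.1)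
Conditions: NaClO2, NaH2PO4, 2-methylbut-2-ene (excess), t-BuOH–H2O, 0 °C to rt
Reagents that add atoms: sodium chlorite, [Na+].[O-]Cl=O
Why: Pinnick oxidation at pH 3–4 with an alkene scavenger for hypochlorite converts the aldehyde to the acid without harming the peroxide or the triene.

Compound list
1 | ethyl but-2-ynoate | CCOC(=O)C#CC | starting material
2 | ethyl (2E)-3-(tributylstannyl)but-2-enoate | CCOC(=O)/C=C(\C)[Sn](CCCC)(CCCC)CCCC | intermediate
3 | ethyl (2E)-4-bromo-3-methylbut-2-enoate | CCOC(=O)/C=C(\C)CBr | starting material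
4 | diethyl (2E,5E)-3,5-dimethylhepta-2,5-dienedioate | CCOC(=O)/C=C(\C)C/C(C)=C/C(=O)OCC | intermediate
5 | (2E,5E)-3,5-dimethylhepta-2,5-diene-1,7-diol | OC/C=C(\C)C/C(C)=C/CO | intermediate
6 | (2S,3S,5S,6S)-2,3:5,6-diepoxy-3,5-dimethylheptane-1,7-diol | C[C@]1(O[C@H]1CO)C[C@]2(C)O[C@H]2CO | intermediate
7 | (2S,3R)-3-hydroperoxy-4-[(2S,3S)-3-(hydroxymethyl)-2-methyloxiran-2-yl]-3-methylbutane-1,2-diol | OC[C@H](O)[C@](C)(OO)C[C@]1(C)O[C@H]1CO | intermediate (not isolated)
8 | (1S,1'S)-1,1'-[(3R,5R)-3,5-dimethyl-1,2-dioxolane-3,5-diyl]di(ethane-1,2-diol) | OC[C@H](O)[C@@]1(C)C[C@](C)([C@@H](O)CO)OO1 | intermediate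
9 | (3R,5R)-3,5-dimethyl-1,2-dioxolane-3,5-dicarbaldehyde | O=C[C@@]1(C)C[C@](C)(C=O)OO1 | intermediate
10 | (3R,5R)-3,5-diethenyl-3,5-dimethyl-1,2-dioxolane | C=C[C@@]1(C)C[C@](C)(C=C)OO1 | intermediate
11 | (3S,5S)-3,5-bis[2-(9-borabicyclo[3.3.1]nonan-9-yl)ethyl]-3,5-dimethyl-1,2-dioxolane | C(C[C@@]1(C)C[C@](C)(CCB2C3CCCC2CCC3)OO1)B1C2CCCC1CCC2 | intermediate (not isolated)
12 | 2,2'-[(3S,5S)-3,5-dimethyl-1,2-dioxolane-3,5-diyl]di(ethan-1-ol) | OCC[C@@]1(C)C[C@](C)(CCO)OO1 | intermediate
13 | 2-[(3S,5R)-5-(2-bromoethyl)-3,5-dimethyl-1,2-dioxolan-3-yl]ethan-1-ol | BrCC[C@@]1(C)C[C@](C)(CCO)OO1 | intermediate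
14 | (3Z)-hex-3-en-1-ol | CC/C=C\CCO | starting material
15 | 5-{[(3Z)-hex-3-en-1-yl]sulfanyl}-1-phenyl-1H-tetrazole | CC/C=C\CCSc1nnnn1-c1ccccc1 | intermediate
16 | 5-{[(3Z)-hex-3-en-1-yl]sulfonyl}-1-phenyl-1H-tetrazole | CC/C=C\CCS(=O)(=O)c1nnnn1-c1ccccc1 | intermediate
17 | pent-4-enal | C=CCCC=O | starting material
18 | (2E)-hepta-2,6-dienal | C=CCC/C=C/C=O | intermediate
19 | (5E,7E,10Z)-trideca-1,5,7,10-tetraene | C=CCC/C=C/C=C/C/C=C\CC | intermediate
20 | 9-[(5E,7E,10Z)-trideca-5,7,10-trien-1-yl]-9-borabicyclo[3.3.1]nonane | CC/C=C\C/C=C/C=C/CCCCB1C2CCCC1CCC2 | intermediate (not isolated)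
21 | 2-[(3S,5S)-3,5-dimethyl-5-[(7E,9E,12Z)-pentadeca-7,9,12-trien-1-yl]-1,2-dioxolan-3-yl]ethan-1-ol | CC/C=C\C/C=C/C=C/CCCCCC[C@@]1(C)C[C@](C)(CCO)OO1 | intermediate
22 | 2-[(3R,5S)-3,5-dimethyl-5-[(7E,9E,12Z)-pentadeca-7,9,12-trien-1-yl]-1,2-dioxolan-3-yl]acetaldehyde | CC/C=C\C/C=C/C=C/CCCCCC[C@@]1(C)C[C@](C)(CC=O)OO1 | intermediate
23 | 2-[(3R,5S)-3,5-dimethyl-5-[(7E,9E,12Z)-pentadeca-7,9,12-trien-1-yl]-1,2-dioxolan-3-yl]acetic acid | CC/C=C\C/C=C/C=C/CCCCCC[C@@]1(C)C[C@](C)(CC(=O)O)OO1 | target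

Total step count: 16. Longest linear sequence: 12 steps (steps 1–9 and 14–16); steps 10–13 build the chain fragment.

Steps most likely to fail

Step 5 (key step). The hydroxyl set free at C2 by the first opening may capture the second epoxide (a competing five-membered ether closure), or acid-induced rearrangement of the epoxy alcohol or fragmentation of the β-hydroxy hydroperoxide may outrun peroxide ring closure. The fallback removes the competing nucleophile instead of tuning the conditions and sets out from 6. Oxidation of both primary alcohols (RuCl3 cat., NaIO4, CCl4–MeCN–H2O) would give (2R,3S,5S,6R)-2,3:5,6-diepoxy-3,5-dimethylheptanedioic acid F1, and TMSCHN2 would give its dimethyl ester, dimethyl (2R,3S,5S,6R)-2,3:5,6-diepoxy-3,5-dimethylheptanedioate F2. In F2 no free hydroxyl is present, the α-carbons are deactivated by the esters, and the hydroxyl formed on opening is an α-hydroxy ester oxygen of low nucleophilicity. Ethereal H2O2 with the same acid catalyst should then give dimethyl (2R,2'R)-2,2'-[(3R,5R)-3,5-dimethyl-1,2-dioxolane-3,5-diyl]bis(2-hydroxyacetate) F3 by the same two inversions. NaBH4 in MeOH reduces both α-hydroxy esters and the route is rejoined at 8.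

Step 14. Pd(0)/PCy3 may reduce or insert into the O–O bond, or β-hydride elimination of the alkyl–palladium intermediate may outrun the alkyl–alkyl coupling. The fallback uses only reaction types proven on peroxides (Wittig, diimide) and sets out from 12. One of its two homotopic hydroxyls is oxidised (TEMPO, PhI(OAc)2, limiting) to 2-[(3R,5S)-5-(2-hydroxyethyl)-3,5-dimethyl-1,2-dioxolan-3-yl]acetaldehyde F4. Wittig olefination with the ylide from [4-(1,3-dioxolan-2-yl)butyl]triphenylphosphonium bromide (NaHMDS, THF, −78 °C) gives 2-[(3S,5S)-5-[(2Z)-6-(1,3-dioxolan-2-yl)hex-2-en-1-yl]-3,5-dimethyl-1,2-dioxolan-3-yl]ethan-1-ol F5. Diimide (2-nitrobenzenesulfonyl hydrazide, Et3N) saturates this alkene, while no other is present, to 2-[(3S,5S)-5-[6-(1,3-dioxolan-2-yl)hexyl]-3,5-dimethyl-1,2-dioxolan-3-yl]ethan-1-ol F6. Mild acid hydrolysis of the acetal gives 7-[(3S,5S)-5-(2-hydroxyethyl)-3,5-dimethyl-1,2-dioxolan-3-yl]heptanal F7, and Wittig reaction with Ph3P=CHCHO gives (2E)-9-[(3S,5S)-5-(2-hydroxyethyl)-3,5-dimethyl-1,2-dioxolan-3-yl]non-2-enal F8. Julia–Kocienski olefination of F8 with sulfone 16 (KHMDS, 2 equiv, the hydroxyl carried as its alkoxide) rejoins the route at 21.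

Step 8. The alkylborane may be oxidised intramolecularly by the neighbouring O–O bond, or hydroboration of the hindered vinyl groups next to quaternary carbons may stay incomplete. The boron-free fallback sets out from 9. Wittig reaction with methoxymethylidenetriphenylphosphorane (from (methoxymethyl)triphenylphosphonium chloride, KHMDS) gives (3R,5R)-3,5-bis[(E)-2-methoxyethenyl]-3,5-dimethyl-1,2-dioxolane F9 (the Z isomers converge on the same aldehyde). Mild aqueous acid (PPTS, acetone–H2O) hydrolyses the enol ethers to 2,2'-[(3R,5R)-3,5-dimethyl-1,2-dioxolane-3,5-diyl]diacetaldehyde F10, and NaBH4 reduction rejoins the route at 12.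

Further compounds
F1 | step 5 | (2R,3S,5S,6R)-2,3:5,6-diepoxy-3,5-dimethylheptanedioic acid | C[C@]1(O[C@H]1C(=O)O)C[C@]2(C)O[C@H]2C(=O)O
F2 | step 5 | dimethyl (2R,3S,5S,6R)-2,3:5,6-diepoxy-3,5-dimethylheptanedioate | C[C@]1(O[C@H]1C(=O)OC)C[C@]2(C)O[C@H]2C(=O)OC
F3 | step 5 | dimethyl (2R,2'R)-2,2'-[(3R,5R)-3,5-dimethyl-1,2-dioxolane-3,5-diyl]bis(2-hydroxyacetate) | COC(=O)[C@H](O)[C@@]1(C)C[C@](C)([C@@H](O)C(=O)OC)OO1
F4 | step 14 | 2-[(3R,5S)-5-(2-hydroxyethyl)-3,5-dimethyl-1,2-dioxolan-3-yl]acetaldehyde | O=CC[C@@]1(C)C[C@](C)(CCO)OO1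
F5 | step 14 | 2-[(3S,5S)-5-[(2Z)-6-(1,3-dioxolan-2-yl)hex-2-en-1-yl]-3,5-dimethyl-1,2-dioxolan-3-yl]ethan-1-ol | O1CCOC1CCC/C=C\C[C@@]1(C)C[C@](C)(CCO)OO1
F6 | step 14 | 2-[(3S,5S)-5-[6-(1,3-dioxolan-2-yl)hexyl]-3,5-dimethyl-1,2-dioxolan-3-yl]ethan-1-ol | O1CCOC1CCCCCC[C@@]1(C)C[C@](C)(CCO)OO1
F7 | step 14 | 7-[(3S,5S)-5-(2-hydroxyethyl)-3,5-dimethyl-1,2-dioxolan-3-yl]heptanal | O=CCCCCCC[C@@]1(C)C[C@](C)(CCO)OO1
F8 | step 14 | (2E)-9-[(3S,5S)-5-(2-hydroxyethyl)-3,5-dimethyl-1,2-dioxolan-3-yl]non-2-enal | O=C/C=C/CCCCCC[C@@]1(C)C[C@](C)(CCO)OO1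
F9 | step 8 | (3R,5R)-3,5-bis[(E)-2-methoxyethenyl]-3,5-dimethyl-1,2-dioxolane | CO/C=C/[C@@]1(C)C[C@](C)(/C=C/OC)OO1
F10 | step 8 | 2,2'-[(3R,5R)-3,5-dimethyl-1,2-dioxolane-3,5-diyl]diacetaldehyde | O=CC[C@@]1(C)C[C@](C)(CC=O)OO1
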